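**Assumption:** Agrimol C is the achiral aspidinol–CH2–(butyryl-phloroglucinol)–CH2–aspidinol trimer. It has no stereocenters, so no enantiocontrol is needed and the SMILES carries no stereo descriptors. Phloroglucinol is made in step 3 rather than purchased.

**Retrosynthetic overview**
- Disconnect both Ar–CH2–Ar bridges by a double oxidative radical cross-coupling: the two free ring C–H positions of butyrylphloroglucinol (6) couple with a benzylic CH3 of the symmetric dimethyl aspidinol-type ketone 8. This avoids formaldehyde chemistry.
- Ketone 8 comes from C,C-dimethylation of the 4-O-methyl ether 7, which comes from selective 4-O-methylation of 6.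
- Compound 6 comes from Hoesch acylation of phloroglucinol (4). Phloroglucinol comes from 3,5-dimethoxyphenol (3), made by C5–H borylation/oxidation of 1,3-dimethoxybenzene (2), which is made from resorcinol (1).
- No ring is constructed. All three arenes derive from resorcinol, the third oxygen is installed by C–H borylation/oxidation, and the two CH2 bridges are formed last.

---

**Step 1**
Reactants: 1 resorcinol
Product: 2 1,3-dimethoxybenzene
Conditions: MeI (2.5 equiv), K2CO3, acetone, reflux
Reagents that add atoms: MeI (CI)
Why: Williamson O-methylation caps both OH groups so that the next step can proceed by steric C–H activation.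

**Step 2**
Reactants: 2 1,3-dimethoxybenzene
Product: 3 3,5-dimethoxyphenol
Conditions: (i) B2pin2, [Ir(cod)OMe]2 (1.5 mol%), dtbpy (3 mol%), THF, 80 °C; (ii) same pot, Oxone, acetone/H2O, rt
Reagents that add atoms: Oxone (KHSO5, [K+].OOS(=O)(=O)[O-]) supplies the new phenolic O
Why: Ir-catalysed C–H borylation of 1,3-disubstituted arenes is governed by sterics and goes to C5, meta to both OMe groups. This is the only position where oxygen is missing for the 1,3,5-pattern. Oxidative deborylation then gives the phenol.

**Step 3**
Reactants: 3 3,5-dimethoxyphenol
Product: 4 phloroglucinol (1,3,5-trihydroxybenzene)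
Conditions: BBr3 (3 equiv), CH2Cl2, −78 °C to rt; then MeOH quench
Reagents that add atoms: none
Why: BBr3 O-demethylation of aryl methyl ethers; no other functional group is present.

**Step 4**
Reactants: 4 phloroglucinol, 5 butyronitrile (CCCC#N)
Product: 6 2,4,6-trihydroxybutyrophenone
Conditions: ZnCl2, HCl (g), Et2O, 0 °C to rt; then H2O, reflux
Reagents that add atoms: butyronitrile (CCCC#N) supplies the butyryl carbons; water (O) supplies the ketone oxygen on ketimine hydrolysis
Why: Hoesch acylation is the standard C-acylation of phloroglucinol. The ring is highly nucleophilic and mono-acylation is self-limiting.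

**Step 5**
Reactants: 6 2,4,6-trihydroxybutyrophenone
Product: 7 1-(2,6-dihydroxy-4-methoxyphenyl)butan-1-one
Conditions: MeI (1.05 equiv), K2CO3 (1.1 equiv), acetone, reflux
Reagents that add atoms: MeI (CI)
Why: The 2,6-OH groups are chelated to the C=O, while the 4-OH is the most acidic and unchelated, so it is methylated selectively.

**Step 6**
Reactants: 7 1-(2,6-dihydroxy-4-methoxyphenyl)butan-1-one
Product: 8 1-(2,6-dihydroxy-4-methoxy-3,5-dimethylphenyl)butan-1-one (symmetric; the two ring methyls are equivalent)
Conditions: MeI (2.5 equiv), NaOMe (2.5 equiv), MeOH, 60 °C, sealed tube
Reagents that add atoms: MeI (CI)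
Why: Phenolate C-alkylation in protic solvent is the established C-methylation of acylphloroglucinols. The 4-OMe group suppresses gem-dimethyl dienone formation, and C3 and C5 are equivalent, so a single symmetric product is possible.

**Step 7**
Reactants: 6 2,4,6-trihydroxybutyrophenone (1.0 equiv), 8 dimethyl ketone (2.6 equiv)
Product: 9 Agrimol C
Conditions: Mes-Acr+ BF4− (5 mol%), Na2S2O8 (3 equiv), HFIP/MeCN 1:1, blue LEDs, 25 °C, N2, 24 h
Reagents that add atoms: none (net loss of 4 H; persulfate is the terminal oxidant)
Why: Proposed new method: this is a double dehydrogenative radical–radical cross-coupling. Acridinium*/SO4•− oxidises both phenols to phenoxyl radicals; HFIP stabilises these radicals and their H-bonding. The hindered, fully substituted phenoxyl radical of 8 is persistent and shifts spin to its ortho CH3 by H-atom relay, giving an o-hydroxybenzyl-type radical (formally a quinone methide•H). The transient phenoxyl radical of 6 has its spin density at the free ring carbons C3 and C5, and cross-couples with it through the benzylic CH2 terminus. This cross-coupling is favoured by the persistent-radical effect; tautomerisation then rearomatises the ring, and the cycle repeats at the other C–H. Compound 8 has no ring C–H, so it cannot self-couple; the product central ring has no C–H left, so it cannot be over-alkylated; and the excess of 8 drives 6 to the bis-adduct. The closest known chemistry is oxidative cross-dehydrogenative benzylation of phenols through o-quinone methides and photoredox phenoxyl-radical couplings. No stereocenter is created.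

---

**Compound list**

| # | Name | SMILES | Role |
|---|---|---|---|
| 1 | resorcinol | Oc1cccc(O)c1 | starting material |
| 2 | 1,3-dimethoxybenzene | COc1cccc(OC)c1 | intermediate |
| 3 | 3,5-dimethoxyphenol | COc1cc(O)cc(OC)c1 | intermediate |
| 4 | phloroglucinol | Oc1cc(O)cc(O)c1 | intermediate |
| 5 | butyronitrile | CCCC#N | starting material |
| 6 | 2,4,6-trihydroxybutyrophenone | CCCC(=O)c1c(O)cc(O)cc1O | intermediate |
| 7 | 1-(2,6-dihydroxy-4-methoxyphenyl)butan-1-one | CCCC(=O)c1c(O)cc(OC)cc1O | intermediate |
| 8 | 1-(2,6-dihydroxy-4-methoxy-3,5-dimethylphenyl)butan-1-one | CCCC(=O)c1c(O)c(C)c(OC)c(C)c1O | intermediate |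
| 9 | Agrimol C (achiral) | CCCC(=O)c1c(O)c(Cc2c(O)c(C)c(OC)c(C(=O)CCC)c2O)c(O)c(Cc2c(O)c(C)c(OC)c(C(=O)CCC)c2O)c1O | target |

Atom check for step 7: C10H12O4 (6) + 2 × C13H18O4 (8) − 4 H = C36H44O12, which matches 9.

**Total steps:** 7
**Longest linear sequence:** 7 (1 → 2 → 3 → 4 → 6 → 7 → 8 → 9)

**Three steps most likely to fail**
1. **Step 7 (radical coupling).** Risks are o-quinone methide dimerisation, PB homodimerisation, over-oxidation and oligomerisation through the remaining ring methyls of the product. Fallback: use a polar route instead. Brominate 8 at the benzylic position (NBS; the ring has no free C–H) and alkylate the dianion of 6 with the resulting o-hydroxybenzyl bromide (o-quinone methide alkylation, aqueous NaOH).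
2. **Step 6 (C,C-dimethylation).** Mono-methylation, O-methylation and gem-dimethylation may compete. Fallback: install the methyls before acylation. Methylate 3 to 1,3,5-trimethoxybenzene (MeI, K2CO3), then do two sequential n-BuLi/MeI lithiation–methylations at the C2 and C4 positions. Finish with butyryl chloride/BCl3 acylation and ortho-demethylation, which gives 8 directly.
3. **Step 5 (selective 4-O-methylation).** The product may be contaminated with the bis-methyl ether and unreacted 6. Fallback: bypass the differentiation. Methylate 3 to 1,3,5-trimethoxybenzene and treat it with butyryl chloride/BCl3. Selective demethylation of the two OMe groups ortho to the ketone gives 7 directly, and a BBr3 step on the acylated product gives 6 if needed.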